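**Direct plan and its weak points**

A direct plan would build the skeleton piece by piece as its heptamethyl ether: Horner–Wadsworth–Emmons olefination to the bromostilbene A1, bromine–lithium exchange and addition to a salicylaldehyde, then conversion of the carbinol into the racemic sulfone A2.
Base would release an ortho-quinone methide from A2, a squaramide would steer the nitronate of the aryl nitromethane A3 onto it to give the nitro adduct A4, Bu3SnH would delete the nitro group to give the heptamethyl ether A5, and BBr3 would cleave seven ethers.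
Weak point 1, the nitronate addition that sets the stereocenter: it is an untested asymmetric C–C bond formation, its adduct can revert by loss of nitronate under the basic two-phase conditions, and it creates a second stereocenter that is only thrown away.
Weak point 2, the nitro detour: the AgNO2 displacement before and the Bu3SnH denitration at 110 °C after the coupling build nothing, and stannyl radicals add reversibly to the stilbene, which would erode the E geometry.
Weak point 3, the sevenfold BBr3 demethylation as last step: HBr and a boron Lewis acid would meet an electron-rich stilbene and a doubly activated benzylic C–H stereocenter, risking olefin protonation, retro-Friedel–Crafts ionization and racemization.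

**Retrosynthetic overview of the new route**

The target is a dimer of oxyresveratrol. Its methine carbon carries the 2,4-dihydroxyphenyl ring C and the CH2 arm to the 3,5-dihydroxyphenyl ring D, and is bonded to C5 of the resorcinol ring A of an intact E-stilbene (rings A and B). Methine and CH2 are the two olefin carbons of a second stilbene.
The key disconnection is the methine–C5 (ring A) bond, cut so that both halves are the same monomer 5. A chiral Brønsted acid would protonate one molecule at the olefin carbon next to the 3,5-dioxygenated ring to give an ortho-quinone methide, and C5 of a second molecule would add to it, as in the presumed biosynthesis. Bond and (S) centre would form together.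
No ring is formed in the route. The four benzene rings come from two bromoresorcinols, joined by a Stille vinylation and a Heck reaction. The only protecting groups are pivalates on the 3,5-dioxygenated ring, which also switch that ring off as a nucleophile.
By design there is no auxiliary nitro group or second stereocenter to delete, no tin radical near the stilbene, and no ether cleavage at the end: the last step is a methoxide transesterification.

Key step: step 4

The acid is defined as the enantiomer that delivers the (S) centre. The sense of induction cannot be derived with certainty and would be checked on the first run.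

**Route**

Step 1
Reactants: 1 5-bromobenzene-1,3-diol
Product: 2 5-bromo-1,3-phenylene bis(2,2-dimethylpropanoate)
Conditions: PivCl (2.3 equiv), Et3N (2.6 equiv), 4-(dimethylamino)pyridine (5 mol%), CH2Cl2, 0 °C → rt
Reagents that add atoms: pivaloyl chloride (PivCl), CC(C)(C)C(Cl)=O
Why: Nucleophilic acyl substitution (amine-catalysed O-acylation) of both phenols should be clean, and the two acyloxy groups later deactivate this ring toward Friedel–Crafts attack and come off with methoxide.

Step 2
Reactants: 2 5-bromo-1,3-phenylene bis(2,2-dimethylpropanoate)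
Product: 3 5-ethenyl-1,3-phenylene bis(2,2-dimethylpropanoate)
Conditions: Bu3SnCH=CH2 (1.15 equiv), Pd(PPh3)4 (3 mol%), toluene, 100 °C, trace BHT; aq. KF work-up
Reagents that add atoms: tributyl(vinyl)stannane, C=C[Sn](CCCC)(CCCC)CCCC
Why: Stille cross-coupling of the slightly electron-poor aryl bromide runs under neutral, base-free conditions that should leave the aryl pivalates untouched.

Step 3
Reactants: 3 5-ethenyl-1,3-phenylene bis(2,2-dimethylpropanoate); 4 4-bromobenzene-1,3-diol
Product: 5 5-[(E)-2-(2,4-dihydroxyphenyl)ethenyl]-1,3-phenylene bis(2,2-dimethylpropanoate)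
Conditions: Pd(OAc)2 (5 mol%), P(o-tol)3 (12 mol%), Et3N (3 equiv), DMF, 100 °C, Ar
Reagents that add atoms: none
Why: Mizoroki–Heck arylation of the terminal styrene (syn insertion, syn β-hydride elimination) should give the E-stilbene; free bromophenols are established Heck partners, and the hindered pivalates should resist transfer to the free phenols.

Step 4
Reactants: 5 5-[(E)-2-(2,4-dihydroxyphenyl)ethenyl]-1,3-phenylene bis(2,2-dimethylpropanoate) (two molecules: one is protonated, one serves as the arene nucleophile)
Product: 7 5-[(E)-2-{5-[(1S)-2-[3,5-bis(2,2-dimethylpropanoyloxy)phenyl]-1-(2,4-dihydroxyphenyl)ethyl]-2,4-dihydroxyphenyl}ethenyl]-1,3-phenylene bis(2,2-dimethylpropanoate), via ortho-quinone methide 6 (not isolated)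
Conditions: N-[4-oxido-2,6-bis[2,4,6-tri(propan-2-yl)phenyl]dinaphtho[2,1-d:1′,2′-f][1,3,2]dioxaphosphepin-4-yl]-1,1,1-trifluoromethanesulfonamide (10 mol%, of the hand that gives (S)-7), CH2Cl2/toluene 1:1, 4 Å MS, −20 °C → rt, Ar, dark; to be stopped near half conversion, unreacted 5 recovered and resubmitted
Reagents that add atoms: none
Why: Proposed new method: the acid would protonate one molecule of 5 at the olefin carbon next to the bis(pivaloyloxy)phenyl ring while its basic phosphoryl site takes up the 2-OH proton, so that the 2,4-dihydroxystilbene is tautomerized to the ortho-quinone methide 6 (further stabilized by the 4-OH) held in the chiral pocket by hydrogen bonds, and a second molecule of 5, bound through its 4-OH, would attack the methide carbon with C5 of its resorcinol ring (ortho to 4-OH, para to 2-OH) and rearomatize to 7, which copies the presumed biosynthetic dimerization of oxyresveratrol. The closest known reaction types are the chiral phosphoric acid and N-triflylphosphoramide catalysed hydroarylations of ortho-hydroxystyrenes through ortho-quinone methides and the asymmetric Friedel–Crafts alkylation of phenols and naphthols by ortho-quinone methides made from ortho-hydroxybenzyl alcohols; new are the 1,2-diaryl olefin as precursor and the self-coupling. No ring is closed. The new stereocenter would be set by the catalyst alone: the E-configured methide lies hydrogen-bonded to the chiral anion, one face is covered by a 2,4,6-triisopropylphenyl group, and the arene, oriented by its own hydrogen bond, adds to the open face to give (S). The step needs protonation at the carbon beside the acyloxy ring, which is secured because only the resorcinol ring with its ortho and para hydroxyls can stabilize the cation; it needs attack by C5 and not by the other ring or the olefin, which is secured because the pivalates switch the 3,5-dioxygenated ring off both as a nucleophile and as the internal trap that would turn an olefin adduct into an aryltetralin, because C3 lies between two hydroxyls, and because a chroman from formal [4+2] addition of the olefin is a benzylic aryl ether that can re-ionize under the acid while C-arylation is irreversible. It also needs dimer and not oligomer, which is addressed by stopping near half conversion and by the confined pocket, which should take up the monomer more readily than the branched dimer.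

Step 5
Reactants: 7 the tetrapivalate dimer
Product: 8 4-[(1S)-1-{5-[(E)-2-(3,5-dihydroxyphenyl)ethenyl]-2,4-dihydroxyphenyl}-2-(3,5-dihydroxyphenyl)ethyl]benzene-1,3-diol (CNP0376747.1)
Conditions: NaOMe (10 equiv), degassed MeOH/THF, 0 °C → rt, Ar; AcOH quench at 0 °C
Reagents that add atoms: none
Why: Base-mediated transesterification (methanolysis) of the four aryl pivalates, with phenoxide as leaving group, needs no acid or Lewis acid, and neither the E-olefin nor the non-acidic triaryl-substituted C–H stereocenter should be touched.

**Compound list**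

1 | 5-bromobenzene-1,3-diol | Oc1cc(O)cc(Br)c1 | starting material
2 | 5-bromo-1,3-phenylene bis(2,2-dimethylpropanoate) | CC(C)(C)C(=O)Oc1cc(Br)cc(OC(=O)C(C)(C)C)c1 | intermediate
3 | 5-ethenyl-1,3-phenylene bis(2,2-dimethylpropanoate) | C=Cc1cc(OC(=O)C(C)(C)C)cc(OC(=O)C(C)(C)C)c1 | intermediate
4 | 4-bromobenzene-1,3-diol | Oc1ccc(Br)c(O)c1 | starting material
5 | 5-[(E)-2-(2,4-dihydroxyphenyl)ethenyl]-1,3-phenylene bis(2,2-dimethylpropanoate) | CC(C)(C)C(=O)Oc1cc(OC(=O)C(C)(C)C)cc(/C=C/c2ccc(O)cc2O)c1 | intermediate
6 | 5-[(2E)-2-(4-hydroxy-6-oxocyclohexa-2,4-dien-1-ylidene)ethyl]-1,3-phenylene bis(2,2-dimethylpropanoate), drawn as the E exocyclic isomer, geometry of this transient species not controlled (not isolated) | O=C1C=C(O)C=C/C1=C\Cc1cc(OC(=O)C(C)(C)C)cc(OC(=O)C(C)(C)C)c1 | intermediate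
7 | 5-[(E)-2-{5-[(1S)-2-[3,5-bis(2,2-dimethylpropanoyloxy)phenyl]-1-(2,4-dihydroxyphenyl)ethyl]-2,4-dihydroxyphenyl}ethenyl]-1,3-phenylene bis(2,2-dimethylpropanoate) | CC(C)(C)C(=O)Oc1cc(OC(=O)C(C)(C)C)cc(/C=C/c2cc([C@@H](Cc3cc(OC(=O)C(C)(C)C)cc(OC(=O)C(C)(C)C)c3)c3ccc(O)cc3O)c(O)cc2O)c1 | intermediate
8 | 4-[(1S)-1-{5-[(E)-2-(3,5-dihydroxyphenyl)ethenyl]-2,4-dihydroxyphenyl}-2-(3,5-dihydroxyphenyl)ethyl]benzene-1,3-diol | Oc1cc(O)cc(/C=C/c2cc([C@@H](Cc3cc(O)cc(O)c3)c3ccc(O)cc3O)c(O)cc2O)c1 | target

**Step count and risk**

Total steps: 5. Longest linear sequence: 5 steps (1 → 2 → 3 → 5 → 7 → 8).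

Steps most likely to fail:

Step 4 (bears the label). The stilbene may be protonated too slowly or without selectivity, so that the acid also activates the product and the olefin of a second monomer competes as nucleophile, leading to oligomers and olefin adducts with poor facial control.
The fallback keeps the bond and the catalyst class but generates the ortho-quinone methide the established way, from an ortho-hydroxybenzyl alcohol whose own ring cannot act as a nucleophile. It sets out from 5, which then serves only as the arene partner, and comes back to the route at 8.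
- Orcinol would be pivaloylated (PivCl, Et3N, 4-(dimethylamino)pyridine) to 5-methyl-1,3-phenylene bis(2,2-dimethylpropanoate) F1.
- Wohl–Ziegler bromination (N-bromosuccinimide, azobisisobutyronitrile, PhCF3, 80 °C) would give 5-(bromomethyl)-1,3-phenylene bis(2,2-dimethylpropanoate) F2.
- Zinc dust and LiCl in THF would convert F2 into {[3,5-bis(2,2-dimethylpropanoyloxy)phenyl]methyl}zinc bromide F3.
- 2,4-Dihydroxybenzaldehyde would be acylated at the non-chelated 4-OH (PivCl 1.05 equiv, Et3N, CH2Cl2, −10 °C) to 4-formyl-3-hydroxyphenyl 2,2-dimethylpropanoate F4.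
- Addition of F3 (2.2 equiv, THF, 0 °C) to F4 would give racemic 5-{2-hydroxy-2-[2-hydroxy-4-(2,2-dimethylpropanoyloxy)phenyl]ethyl}-1,3-phenylene bis(2,2-dimethylpropanoate) F5.
- With 4-hydroxy-2,6-bis[2,4,6-tri(propan-2-yl)phenyl]dinaphtho[2,1-d:1′,2′-f][1,3,2]dioxaphosphepine 4-oxide (10 mol%, of the appropriate hand for (S)-F7), 5 (3 equiv), CH2Cl2, 4 Å MS, −20 °C, F5 would lose water to 5-[(2E)-2-{4-[(2,2-dimethylpropanoyl)oxy]-6-oxocyclohexa-2,4-dien-1-ylidene}ethyl]-1,3-phenylene bis(2,2-dimethylpropanoate) F6, at a temperature at which 5 alone should be inert to this weaker acid.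
- The known asymmetric Friedel–Crafts alkylation of a phenol by such a methide, here at C5 of 5, would give 5-[(E)-2-{5-[(1S)-2-[3,5-bis(2,2-dimethylpropanoyloxy)phenyl]-1-[2-hydroxy-4-(2,2-dimethylpropanoyloxy)phenyl]ethyl]-2,4-dihydroxyphenyl}ethenyl]-1,3-phenylene bis(2,2-dimethylpropanoate) F7.
- The methoxide conditions of step 5 would then cleave five pivalates and deliver 8.

Step 3. Oxidative addition into the electron-rich bromoresorcinol may be slow, with catalyst decay to palladium black and base-mediated pivaloyl transfer to the free phenols at 100 °C.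
The fallback replaces the Heck reaction by a Suzuki–Miyaura coupling at lower temperature; it sets out from 3 and comes back at 5.
- Cross-metathesis of 3 with vinylboronic acid pinacol ester (second-generation Grubbs catalyst, (H2IMes)(PCy3)Cl2Ru=CHPh, CH2Cl2, 40 °C) would give 5-[(E)-2-(4,4,5,5-tetramethyl-1,3,2-dioxaborolan-2-yl)ethenyl]-1,3-phenylene bis(2,2-dimethylpropanoate) F8.
- F8 would be coupled with 4 (Pd(OAc)2, 2-dicyclohexylphosphino-2′,6′-dimethoxybiphenyl, K3PO4, THF/H2O, 40 °C) to give 5 with the E geometry fixed by the boronate.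

Step 5. Methanolysis of the hindered esters may stall as ring phenoxides build up, and the polyphenolate may be oxidized by traces of air.
The fallback replaces transesterification by hydride reduction under aprotic conditions (no new compound, F0); it sets out from 7 and comes back at 8. i-Bu2AlH (14 equiv) in CH2Cl2/THF at −78 → −40 °C would reduce the four pivalates, with Rochelle salt and dilute acid work-up.

**Further compounds**

F1 | step 4 | 5-methyl-1,3-phenylene bis(2,2-dimethylpropanoate) | Cc1cc(OC(=O)C(C)(C)C)cc(OC(=O)C(C)(C)C)c1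
F2 | step 4 | 5-(bromomethyl)-1,3-phenylene bis(2,2-dimethylpropanoate) | BrCc1cc(OC(=O)C(C)(C)C)cc(OC(=O)C(C)(C)C)c1
F3 | step 4 | {[3,5-bis(2,2-dimethylpropanoyloxy)phenyl]methyl}zinc bromide | Br[Zn]Cc1cc(OC(=O)C(C)(C)C)cc(OC(=O)C(C)(C)C)c1
F4 | step 4 | 4-formyl-3-hydroxyphenyl 2,2-dimethylpropanoate | CC(C)(C)C(=O)Oc1ccc(C=O)c(O)c1
F5 | step 4 | 5-{2-hydroxy-2-[2-hydroxy-4-(2,2-dimethylpropanoyloxy)phenyl]ethyl}-1,3-phenylene bis(2,2-dimethylpropanoate), racemic | CC(C)(C)C(=O)Oc1ccc(C(O)Cc2cc(OC(=O)C(C)(C)C)cc(OC(=O)C(C)(C)C)c2)c(O)c1
F6 | step 4 | 5-[(2E)-2-{4-[(2,2-dimethylpropanoyl)oxy]-6-oxocyclohexa-2,4-dien-1-ylidene}ethyl]-1,3-phenylene bis(2,2-dimethylpropanoate), transient | O=C1C=C(OC(=O)C(C)(C)C)C=C/C1=C\Cc1cc(OC(=O)C(C)(C)C)cc(OC(=O)C(C)(C)C)c1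
F7 | step 4 | 5-[(E)-2-{5-[(1S)-2-[3,5-bis(2,2-dimethylpropanoyloxy)phenyl]-1-[2-hydroxy-4-(2,2-dimethylpropanoyloxy)phenyl]ethyl]-2,4-dihydroxyphenyl}ethenyl]-1,3-phenylene bis(2,2-dimethylpropanoate) | CC(C)(C)C(=O)Oc1cc(OC(=O)C(C)(C)C)cc(/C=C/c2cc([C@@H](Cc3cc(OC(=O)C(C)(C)C)cc(OC(=O)C(C)(C)C)c3)c3ccc(OC(=O)C(C)(C)C)cc3O)c(O)cc2O)c1
F8 | step 3 | 5-[(E)-2-(4,4,5,5-tetramethyl-1,3,2-dioxaborolan-2-yl)ethenyl]-1,3-phenylene bis(2,2-dimethylpropanoate) | CC(C)(C)C(=O)Oc1cc(OC(=O)C(C)(C)C)cc(/C=C/B2OC(C)(C)C(C)(C)O2)c1
F0 | step 5 | none | none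
A1 | direct plan | (E)-1-bromo-5-[2-(3,5-dimethoxyphenyl)ethenyl]-2,4-dimethoxybenzene | COc1cc(OC)cc(/C=C/c2cc(Br)c(OC)cc2OC)c1
A2 | direct plan | 2-[{5-[(E)-2-(3,5-dimethoxyphenyl)ethenyl]-2,4-dimethoxyphenyl}(4-methylbenzenesulfonyl)methyl]-5-methoxyphenol, racemic | COc1cc(OC)cc(/C=C/c2cc(C(c3ccc(OC)cc3O)S(=O)(=O)c3ccc(C)cc3)c(OC)cc2OC)c1
A3 | direct plan | 1,3-dimethoxy-5-(nitromethyl)benzene | COc1cc(C[N+](=O)[O-])cc(OC)c1
A4 | direct plan | 2-[(1S)-1-{5-[(E)-2-(3,5-dimethoxyphenyl)ethenyl]-2,4-dimethoxyphenyl}-2-(3,5-dimethoxyphenyl)-2-nitroethyl]-5-methoxyphenol, epimer mixture at the nitro-bearing carbon | COc1cc(OC)cc(/C=C/c2cc([C@@H](C(c3cc(OC)cc(OC)c3)[N+](=O)[O-])c3ccc(OC)cc3O)c(OC)cc2OC)c1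
A5 | direct plan | 2-[(1S)-1-{5-[(E)-2-(3,5-dimethoxyphenyl)ethenyl]-2,4-dimethoxyphenyl}-2-(3,5-dimethoxyphenyl)ethyl]-5-methoxyphenol | COc1cc(OC)cc(/C=C/c2cc([C@@H](Cc3cc(OC)cc(OC)c3)c3ccc(OC)cc3O)c(OC)cc2OC)c1
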